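**Plan**

1. Numbering: C1 is the quaternary oxirane carbon bearing C7H2OBz, C2 is CH–OBz, C3 is CH–OH, C4=C5 is the alkene, C6 is the oxirane CH. The oxirane O, C2–O and C3–O lie on one face ("lower"), C7 on the other ("upper"); in this numbering the target is 1S,2R,3R,6S.
2. Enabling feature: C1–O and C2–O are cis on neighbouring ring carbons, and C1 is the para carbon of a phenol-derived 4-hydroxycyclohexa-2,5-dienone. The C1 hydroxyl can therefore pass oxygen to C2 across a boron atom (ring C1–O–B–O–C2) that is removed afterwards.
3. Cuts, last to first: C3–H (ketone reduction), the C2 ester, C6–O of the oxirane (C1–O displaces a C6 sulfonate), C4=C5 with C6–O (Wharton transposition of a C4-keto C5,C6-oxirane), C3–O (Rubottom), C2–O (tethered oxa-Michael), C1–O (phenol dearomatisation with water), the C7 ester.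
4. Forward: arene → achiral dienone ring → temporary cis-fused dioxaborolane → transient C5,C6-oxirane → C1,C6-oxirane. No C–C bond is made; the six ring carbons and C7 come from 4-hydroxybenzyl alcohol.
5. Stereochemistry: C1 and C2 come from the catalyst's choice of one enone arm plus the tether. C6 comes from peroxide attack anti to C1–O, then inversion on oxirane closure. C3 comes from the last hydride delivery anti to C2–OBz and the oxirane.

Key step: step 3

Assumption: the sense of arm selection by cinchona thioureas on a p-quinol cannot be predicted with confidence; the quinine-derived catalyst is written for the series drawn, and the quinidine-derived pseudoenantiomer would be used if the sense is the opposite.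

**Route**

Step 1
Reactants: 1 4-hydroxybenzyl alcohol; 2 benzoic acid
Product: 3 4-hydroxybenzyl benzoate
Conditions: PPh3, DIAD, THF, 0 °C → rt
Reagents that add atoms: none
Why: Mitsunobu esterification, in which only the carboxylic acid is acidic enough to protonate the betaine and act as nucleophile toward the activated benzylic alcohol, so the phenol should stay free (no stereocentre).

Step 2
Reactants: 3 4-hydroxybenzyl benzoate
Product: 4 4-(benzoyloxymethyl)-4-hydroxycyclohexa-2,5-dienone
Conditions: PhI(OAc)2, MeCN/H2O (4:1), 0 °C
Reagents that add atoms: water, O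
Why: Oxidative dearomatisation of a para-substituted phenol, in which water adds to the para carbon of the O-iodanyl phenol to give the p-quinol; the new carbinol carbon carries two identical enone arms and is not yet stereogenic.

Step 3
Reactants: 4 p-quinol; 5 phenylboronic acid
Product: 7 cis-fused phenylboronate of the C1/C2 diol enone, via boronic hemiester 6 (not isolated)
Conditions: N-[3,5-bis(trifluoromethyl)phenyl]-N'-[(8α,9S)-6'-methoxycinchonan-9-yl]thiourea (15 mol %), 4 Å MS, toluene, rt
Reagents that add atoms: none
Why: Proposed new method: the tertiary C1 hydroxyl and PhB(OH)2 condense reversibly to hemiester 6, whose remaining B–OH, made more nucleophilic by the quinuclidine nitrogen, adds to C2 of the enone arm that the thiourea holds by hydrogen bonding to the carbonyl, and proton transfer to C3 releases the catalyst. The closest known reaction type is the amine–thiourea-catalysed oxa-Michael addition of γ-hydroxy enones through boronic acid hemiesters, combined here with the tethered oxa-Michael desymmetrisation known for p-quinols with acetal tethers. The 1,3,2-dioxaborolane (C1, O, B, O, C2) closes 5-exo-trig. The new C2–O bond must be cis to C1–O because a five-membered bridge cannot span both faces, and C1 becomes stereogenic, its absolute configuration and that of C2 being fixed by which enantiotopic arm the catalyst activates. The step needs arm selection (catalyst), cis fusion (tether) and mono-addition, the last secured because the cyclised boron carries no further B–OH.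

Step 4
Reactants: 7 cis-fused phenylboronate
Product: 8 cis-C1,C2-diol enone
Conditions: pinacol (3 equiv), THF, rt
Reagents that add atoms: none
Why: Boronic ester transesterification onto pinacol under neutral conditions should free the diol without β-elimination of the new β-hydroxy ketone; only B–O bonds break, so C1 and C2 are unchanged.

Step 5
Reactants: 8 cis-C1,C2-diol enone
Product: 9 tris(triethylsilyl) dienol ether
Conditions: Et3SiOTf (3.5 equiv), Et3N, CH2Cl2, −78 → 0 °C
Reagents that add atoms: triethylsilyl trifluoromethanesulfonate, CC[Si](CC)(CC)OS(=O)(=O)C(F)(F)F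
Why: Silyl triflate/amine silylation of both hydroxyls and soft enolisation of the ketone toward C3, the only enolisable position because C1 is quaternary, gives the cross-conjugated silyl dienol ether without a free enolate that could expel C2–O.

Step 6
Reactants: 9 tris(triethylsilyl) dienol ether
Product: 11 C3-silyloxy enone, via silyloxy oxirane 10 (not isolated)
Conditions: mCPBA, NaHCO3, CH2Cl2, −20 → 0 °C
Reagents that add atoms: 3-chloroperbenzoic acid, OOC(=O)c1cccc(Cl)c1
Why: Rubottom oxidation, in which the peracid epoxidises the electron-rich C3=C4 enol ether anti to the allylic C2–OSiEt3 and ring opening with 1,4-silyl shift gives the C3 silyloxy ketone; the C3 configuration (expected trans to C2–O) is of no consequence because C3 is later oxidised and reset.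

Step 7
Reactants: 11 C3-silyloxy enone
Product: 12 C5,C6-epoxy ketone
Conditions: t-BuOOH (decane), Triton B (benzyltrimethylammonium hydroxide, cat.), THF, 0 °C
Reagents that add atoms: tert-butyl hydroperoxide, CC(C)(C)OO
Why: Weitz–Scheffer nucleophilic epoxidation, in which t-BuOO− should add axially to C6 anti to the axial C1–OSiEt3 bond (all other substituents equatorial), as 4-silyloxycyclohexenones do, and the enolate closes on the same face, placing the oxirane trans to C1–O and setting C5 and C6.

Step 8
Reactants: 12 C5,C6-epoxy ketone
Product: 14 C6 allylic alcohol, via epoxy hydrazone 13 (not isolated)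
Conditions: N2H4·H2O, AcOH, MeOH, 0 °C → rt
Reagents that add atoms: none
Why: Wharton transposition, in which the C4 hydrazone opens the oxirane to an alkenyldiazene that loses N2, leaving C4=C5 and the C6 hydroxyl with its C6–O bond, and so its upper-face configuration, untouched.

Step 9
Reactants: 14 C6 allylic alcohol
Product: 16 C1,C6-epoxy diol, via allylic mesylate 15 (not isolated)
Conditions: Ms2O, Et3N, THF, 0 °C; then Bu4NF (THF), same flask, 0 °C → rt
Reagents that add atoms: none
Why: Sulfonylation of the only free hydroxyl, then fluoride removes the three silyl groups and the C1 oxygen displaces the anti-periplanar C6 mesylate in an intramolecular Williamson closure (3-exo-tet) with inversion at C6, putting the oxirane oxygen on the lower face, while the ammonium salt from the first stage buffers the fluoride so the C7 benzoate should not migrate.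

Step 10
Reactants: 16 C1,C6-epoxy diol
Product: 17 C3 ketone with free C2 hydroxyl
Conditions: MnO2 (activated), CH2Cl2, rt
Reagents that add atoms: none
Why: MnO2 oxidises allylic alcohols selectively, so C3–OH should become the enone carbonyl while the non-allylic C2–OH is left.

Step 11
Reactants: 17 C3 ketone with free C2 hydroxyl; 18 benzoyl chloride
Product: 19 C2 benzoate of the epoxy enone
Conditions: pyridine, DMAP (cat.), CH2Cl2, 0 °C
Reagents that add atoms: none
Why: Pyridine-mediated O-acylation of the only hydroxyl, with a weak base at low temperature chosen to avoid enolisation toward C2; the C2 configuration is untouched.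

Step 12
Reactants: 19 C2 benzoate of the epoxy enone
Product: 20 target
Conditions: NaBH4, CeCl3·7H2O, MeOH, −78 °C
Reagents that add atoms: none
Why: Luche 1,2-reduction, in which hydride should add to C3 from the upper face, anti to the adjacent C2–OBz and to the oxirane oxygen, giving the C3 hydroxyl cis to both.

**Compound list**

1 | 4-hydroxybenzyl alcohol | OCc1ccc(O)cc1 | starting material
2 | benzoic acid | OC(=O)c1ccccc1 | starting material
3 | 4-hydroxybenzyl benzoate | O=C(OCc1ccc(O)cc1)c1ccccc1 | intermediate
4 | 4-(benzoyloxymethyl)-4-hydroxycyclohexa-2,5-dienone (achiral p-quinol; its C4 is C1 of the target) | O=C1C=CC(O)(COC(=O)c2ccccc2)C=C1 | intermediate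
5 | phenylboronic acid | OB(O)c1ccccc1 | starting material
6 | boronic hemiester of 4, C1–O–B(OH)Ph | O=C1C=CC(OB(O)c2ccccc2)(COC(=O)c2ccccc2)C=C1 | intermediate (not isolated)
7 | cis-fused 2-phenyl-1,3,2-dioxaborolane on C1–O/C2–O of 1-(benzoyloxymethyl)cyclohex-5-en-4-one; both O lower face, C7 upper | O=C1C[C@H]2OB(c3ccccc3)O[C@@]2(COC(=O)c2ccccc2)C=C1 | intermediate
8 | 1-(benzoyloxymethyl)-1,2-dihydroxycyclohex-5-en-4-one; C1–OH and C2–OH cis, lower face | O=C(OC[C@@]1(O)[C@H](O)CC(=O)C=C1)c1ccccc1 | intermediate
9 | C1,C2-bis(triethylsilyloxy) dienol ether C3=C4(OSiEt3)–C5=C6; C1–O and C2–O lower face | O=C(OC[C@@]1(O[Si](CC)(CC)CC)[C@H](O[Si](CC)(CC)CC)C=C(O[Si](CC)(CC)CC)C=C1)c1ccccc1 | intermediate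
10 | C3,C4-oxirane of 9 on the upper face, C4 bearing OSiEt3 | O=C(OC[C@@]1(O[Si](CC)(CC)CC)[C@H](O[Si](CC)(CC)CC)[C@H]2O[C@@]2(O[Si](CC)(CC)CC)C=C1)c1ccccc1 | intermediate (not isolated)
11 | 1,2,3-tris(triethylsilyloxy)cyclohex-5-en-4-one; C1–O and C2–O lower face, C3–O upper face | O=C(OC[C@@]1(O[Si](CC)(CC)CC)[C@H](O[Si](CC)(CC)CC)[C@@H](O[Si](CC)(CC)CC)C(=O)C=C1)c1ccccc1 | intermediate
12 | C5,C6-epoxy ketone of 11; oxirane on the upper face, trans to C1–O | O=C(OC[C@@]1(O[Si](CC)(CC)CC)[C@H](O[Si](CC)(CC)CC)[C@@H](O[Si](CC)(CC)CC)C(=O)[C@H]2O[C@@H]12)c1ccccc1 | intermediate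
13 | C4 hydrazone of 12 | O=C(OC[C@@]1(O[Si](CC)(CC)CC)[C@H](O[Si](CC)(CC)CC)[C@@H](O[Si](CC)(CC)CC)C(=NN)[C@H]2O[C@@H]12)c1ccccc1 | intermediate (not isolated)
14 | cyclohex-4-ene with C6–OH on the upper face; C1–, C2–, C3–OSiEt3 as in 11 | O=C(OC[C@@]1(O[Si](CC)(CC)CC)[C@H](O[Si](CC)(CC)CC)[C@@H](O[Si](CC)(CC)CC)C=C[C@H]1O)c1ccccc1 | intermediate
15 | C6 methanesulfonate of 14 | O=C(OC[C@@]1(O[Si](CC)(CC)CC)[C@H](O[Si](CC)(CC)CC)[C@@H](O[Si](CC)(CC)CC)C=C[C@H]1OS(C)(=O)=O)c1ccccc1 | intermediate (not isolated)
16 | C1,C6-epoxy C2,C3-diol; oxirane O and C2–OH lower face, C3–OH upper face, C4=C5, C7–OBz | O=C(OC[C@]12O[C@H]1C=C[C@H](O)[C@H]2O)c1ccccc1 | intermediate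
17 | C3 ketone of 16 (enone C3(=O)–C4=C5) with free C2–OH | O=C(OC[C@]12O[C@H]1C=CC(=O)[C@H]2O)c1ccccc1 | intermediate
18 | benzoyl chloride | O=C(Cl)c1ccccc1 | starting material
19 | C2 benzoate of 17 | O=C(OC[C@]12O[C@H]1C=CC(=O)[C@H]2OC(=O)c1ccccc1)c1ccccc1 | intermediate
20 | target: C1,C6-oxirane, C2–OBz and C3–OH all on the lower face, C4=C5, C7H2OBz on the upper face (1S,2R,3R,6S) | O=C(OC[C@]12O[C@H]1C=C[C@@H](O)[C@H]2OC(=O)c1ccccc1)c1ccccc1 | target

**Count and risks**

Total steps: 12. Longest linear sequence: 12 (1 → 20).

Step 3 (key step, proposed new method). The catalyst may discriminate poorly between the two enantiotopic enone arms, reversible retro-oxa-Michael and re-addition may erode enantiopurity, and hemiester formation at the hindered tertiary hydroxyl may be slow. Fallback, from 4 to 8: the p-quinol and 4-methoxybenzaldehyde are combined with a chiral BINOL phosphoric acid, (R)- or (S)-3,3'-bis(2,4,6-triisopropylphenyl)-1,1'-binaphthyl-2,2'-diyl hydrogen phosphate, over 4 Å MS in CH2Cl2. Hemiacetal formation at the C1 hydroxyl and acid-catalysed oxa-Michael closure, the Brønsted acid cascade known for p-quinols and their hydroperoxide analogues, should give the cis-fused 2-(4-methoxyphenyl)-1,3-dioxolane F1. 80% aqueous AcOH at rt then hydrolyses the acetal to diol 8, where the route resumes.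

Step 7. The peroxide may attack the wrong face of C6, or base-induced β-elimination of the C2 silyloxy group may outrun conjugate addition; the Wharton step that follows is also capricious on hindered substrates.

Step 11. Enolisation of the ketol toward C2 during acylation may open the neighbouring oxirane and lead to aromatisation, and MnO2 in step 10 may over-oxidise the ketol. Fallback, from 16 to 19: Et3SiCl/imidazole silylates the more accessible allylic C3 hydroxyl to the C3 silyl ether F2. PhCOCl/pyridine/DMAP benzoylates C2–OH at the alcohol oxidation level to the silyl ether benzoate F3. HF·pyridine removes the silyl group to give the C3 epimer of the target F4. Dess–Martin periodinane (NaHCO3, CH2Cl2) oxidises C3–OH to keto benzoate 19, which enters step 12.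

**Further compounds**

F1 | step 3 | cis-fused 2-(4-methoxyphenyl)-1,3-dioxolane on C1–O/C2–O of the enone (acetal carbon configuration left open; it is lost on hydrolysis) | O=C1C[C@H]2OC(c3ccc(OC)cc3)O[C@@]2(COC(=O)c2ccccc2)C=C1
F2 | step 11 | C3 triethylsilyl ether of 16 | O=C(OC[C@]12O[C@H]1C=C[C@H](O[Si](CC)(CC)CC)[C@H]2O)c1ccccc1
F3 | step 11 | C2 benzoate of F2 | O=C(OC[C@]12O[C@H]1C=C[C@H](O[Si](CC)(CC)CC)[C@H]2OC(=O)c1ccccc1)c1ccccc1
F4 | step 11 | C3 epimer of the target (C3–OH on the upper face) | O=C(OC[C@]12O[C@H]1C=C[C@H](O)[C@H]2OC(=O)c1ccccc1)c1ccccc1
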